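**Plan**

- Retrosynthesis: the two MOM ethers and a temporary C5 chlorine come off last. The O1–C8a and C4–C4a bonds of ring C are then cut together, leaving a 3-chloro-5-alkoxybenzyne (ring A) and an (S)-β-hydroxy N-methoxy-N-methylamide that carries O1–C2–C3–C4 and ring B.
- Enabling feature: the adjacent ring A carbons C8a and C4a bear an ether oxygen (O1) and an acyl carbon (C4) that are linked through C2–C3. This ortho nucleophile/electrophile pattern is what an aryne takes up in one 1,2-difunctionalisation that closes the six-membered ring C.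
- Forward, ring B piece: MOM ether, double prenyl coupling, Claisen condensation, asymmetric transfer hydrogenation. Ring A aryne precursor, made separately: Dakin oxidation, retro-Brook/triflation, MOM ether.
- The fragments are joined in the aryne annulation, which forms ring C; hydrodechlorination and MOM cleavage finish the route.
- Stereochemistry: the only stereocentre, C2 (S), is set by catalyst control in the ketone transfer hydrogenation and carried through with no bond to it broken.

Key step: step 8

Remark: the four building blocks marked as starting materials in the compound list are taken as catalogue chemicals; atom numbers (O1 to C8a) and ring letters (A, B, C) follow flavanone usage.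

**Route**

Step 1
Reactants: 1 methyl 3,5-dibromo-4-hydroxybenzoate
Product: 2 methyl 3,5-dibromo-4-(methoxymethoxy)benzoate
Conditions: NaH, DMF, 0 °C; MOMCl, 0 °C → rt
Reagents that add atoms: chloromethyl methyl ether (MOMCl), COCCl
Why: O-alkylation of the acidic 2,6-dibromophenolate by the highly reactive chloromethyl ether (Williamson-type acetal formation) should mask the phenol as an ether that survives base, fluoride and palladium chemistry.

Step 2
Reactants: 2 methyl 3,5-dibromo-4-(methoxymethoxy)benzoate; 3 4,4,5,5-tetramethyl-2-(3-methylbut-2-en-1-yl)-1,3,2-dioxaborolane (prenylboronic acid pinacol ester)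
Product: 4 methyl 4-(methoxymethoxy)-3,5-bis(3-methylbut-2-en-1-yl)benzoate
Conditions: Pd(OAc)2 (5 mol%), t-BuXPhos (10 mol%), K3PO4 (aq), MeCN, 70 °C
Reagents that add atoms: none
Why: A double Suzuki–Miyaura coupling of the electron-poor aryl bromide with the allylic boronate should give the linear prenyl arene, because the bulky biaryl di-tert-butylphosphine is used for α-selective reductive elimination.

Step 3
Reactants: 4 methyl 4-(methoxymethoxy)-3,5-bis(3-methylbut-2-en-1-yl)benzoate; 5 N-methoxy-N-methylacetamide
Product: 7 N-methoxy-3-[4-(methoxymethoxy)-3,5-bis(3-methylbut-2-en-1-yl)phenyl]-N-methyl-3-oxopropanamide, via lithium enolate 6 (not isolated)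
Conditions: 5, LiN(i-Pr)2 (2.2 equiv each), THF, −78 °C; then 4, −78 → 0 °C; aq NH4Cl
Reagents that add atoms: none
Why: A crossed Claisen condensation of the amide enolate with the non-enolisable aryl ester should stop at the β-keto amide, because the product is held as its enolate until the quench.

Step 4
Reactants: 7 N-methoxy-3-[4-(methoxymethoxy)-3,5-bis(3-methylbut-2-en-1-yl)phenyl]-N-methyl-3-oxopropanamide
Product: 8 (3S)-3-hydroxy-N-methoxy-3-[4-(methoxymethoxy)-3,5-bis(3-methylbut-2-en-1-yl)phenyl]-N-methylpropanamide
Conditions: RuCl[(S,S)-TsDPEN](p-cymene) (1 mol%), HCO2H/Et3N (5:2), DMF, 30 °C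
Reagents that add atoms: none
Why: Noyori-type asymmetric transfer hydrogenation of the aryl ketone by outer-sphere hydride delivery should give the (S)-carbinol under control of the (S,S)-diamine ligand (the sense known for aryl alkyl ketones), and the ruthenium hydride leaves the prenyl alkenes and the amide untouched.

Step 5
Reactants: 9 3-bromo-5-chloro-4-hydroxybenzaldehyde
Product: 11 2-bromo-6-chlorobenzene-1,4-diol, via aryl formate 10 (not isolated)
Conditions: H2O2 (30% aq), NaOH (aq), THF, 0 °C → rt, N2; then dil. HCl
Reagents that add atoms: hydrogen peroxide, OO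
Why: Dakin oxidation of a para-hydroxybenzaldehyde (aryl migration in the peroxide adduct of the phenolate, then formate hydrolysis) should replace the formyl group by hydroxyl.

Step 6
Reactants: 11 2-bromo-6-chlorobenzene-1,4-diol
Product: 15 2-chloro-4-hydroxy-6-(trimethylsilyl)phenyl trifluoromethanesulfonate, via bis(silyl) ether 12 (not isolated), via lithium phenolate 13 (not isolated), via silyl ether triflate 14 (not isolated)
Conditions: HMDS, THF, 65 °C, evaporate; n-BuLi, THF, −78 °C; Tf2O, −78 → 0 °C; aq citric acid
Reagents that add atoms: hexamethyldisilazane (HMDS), C[Si](C)(C)N[Si](C)(C)C; trifluoromethanesulfonic anhydride (Tf2O), O=S(=O)(OS(=O)(=O)C(F)(F)F)C(F)(F)F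
Why: Silylation of both phenols, bromine–lithium exchange (chlorine is inert at −78 °C) and retro-Brook 1,3 O→C silyl migration should put SiMe3 on carbon and leave only the oxygen between Cl and SiMe3 as a lithium phenolate, which alone is triflated, while the other aryl O–SiMe3 ether is hydrolysed on acidic work-up, so the two hydroquinone oxygens are told apart without a selective protection.

Step 7
Reactants: 15 2-chloro-4-hydroxy-6-(trimethylsilyl)phenyl trifluoromethanesulfonate
Product: 16 2-chloro-4-(methoxymethoxy)-6-(trimethylsilyl)phenyl trifluoromethanesulfonate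
Conditions: MOMCl, i-Pr2NEt, CH2Cl2, 0 °C → rt
Reagents that add atoms: chloromethyl methyl ether (MOMCl), COCCl
Why: Amine-mediated MOM ether formation on the unhindered phenol should proceed without fluoride or strong base, so the ortho-silylaryl triflate stays intact.

Step 8
Reactants: 8 (3S)-3-hydroxy-N-methoxy-3-[4-(methoxymethoxy)-3,5-bis(3-methylbut-2-en-1-yl)phenyl]-N-methylpropanamide; 16 2-chloro-4-(methoxymethoxy)-6-(trimethylsilyl)phenyl trifluoromethanesulfonate
Product: 21 (2S)-5-chloro-7-(methoxymethoxy)-2-[4-(methoxymethoxy)-3,5-bis(3-methylbut-2-en-1-yl)phenyl]-2,3-dihydro-4H-chromen-4-one, via sodium alkoxide 17 (not isolated), via aryne 18 (not isolated), via aryl anion 19 (not isolated), via hemiaminal alkoxide 20 (not isolated)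
Conditions: 8, NaH, THF, 0 °C; then 16 (1.5 equiv), KF, 18-crown-6, THF, −20 °C → rt; aq NH4Cl, 0 °C
Reagents that add atoms: none
Why: Proposed new method: fluoride removes SiMe3 from 16 and triflate leaves to give aryne 18; the alkoxide oxygen of 17 adds to the aryne carbon remote from chlorine (the future C8a), and the resulting aryl anion 19 at the carbon next to chlorine (the future C4a) closes ring C by 6-exo-trig attack on the tethered N-methoxy-N-methylamide carbonyl, so that O1–C8a and C4–C4a arise in one formal [4+2] annulation. The closest known reaction types are the aryne annulation of salicylate esters to xanthones (phenoxide addition followed by intramolecular acyl substitution) and aryne σ-insertion into C(=O)–X bonds; new here is an aliphatic β-alkoxide as nucleophile paired with an amide acceptor. The tetrahedral adduct 20 keeps the ketone masked until the near-neutral quench, which prevents over-addition and the base-induced retro-oxa-Michael ring opening that would racemise a free flavanone. No new stereocentre is formed, and C2 comes from 8 with retention because none of its bonds is broken. The step needs regioselectivity (O at C8a, not C4a), which the C5 chlorine secures by distorting the aryne and inductively stabilising the adjacent carbanion, outweighing the weaker opposing effect of the C7 ether; it also needs capture of 19 by the carbonyl faster than chloride loss or protonation, which the six-membered geometry, the absence of proton donors after NaH deprotonation and the low temperature should favour.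

Step 9
Reactants: 21 (2S)-5-chloro-7-(methoxymethoxy)-2-[4-(methoxymethoxy)-3,5-bis(3-methylbut-2-en-1-yl)phenyl]-2,3-dihydro-4H-chromen-4-one
Product: 22 (2S)-7-(methoxymethoxy)-2-[4-(methoxymethoxy)-3,5-bis(3-methylbut-2-en-1-yl)phenyl]-2,3-dihydro-4H-chromen-4-one
Conditions: Pd(OAc)2 (5 mol%), XPhos (10 mol%), HCO2Na, DMF, 80 °C
Reagents that add atoms: none
Why: Palladium-catalysed transfer hydrodehalogenation (oxidative addition of zerovalent palladium to the C–Cl bond activated by the ortho carbonyl, formate exchange, decarboxylation, C–H reductive elimination) should remove the helper chlorine under weakly basic conditions that leave the trisubstituted alkenes and C2 alone.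

Step 10
Reactants: 22 (2S)-7-(methoxymethoxy)-2-[4-(methoxymethoxy)-3,5-bis(3-methylbut-2-en-1-yl)phenyl]-2,3-dihydro-4H-chromen-4-one
Product: 23 abyssinone-IV, (2S)-7-hydroxy-2-[4-hydroxy-3,5-bis(3-methylbut-2-en-1-yl)phenyl]-2,3-dihydro-4H-chromen-4-one
Conditions: HCl (3 M aq), MeOH, 40 °C
Reagents that add atoms: none
Why: Acid-catalysed acetal exchange with methanol should cleave both MOM ethers under conditions mild enough to spare the ortho-prenyl phenol (no chroman formation) and the C2 configuration.

**Compound list**

1 | methyl 3,5-dibromo-4-hydroxybenzoate | COC(=O)c1cc(Br)c(O)c(Br)c1 | starting material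
2 | methyl 3,5-dibromo-4-(methoxymethoxy)benzoate | COCOc1c(Br)cc(cc1Br)C(=O)OC | intermediate
3 | 4,4,5,5-tetramethyl-2-(3-methylbut-2-en-1-yl)-1,3,2-dioxaborolane | CC(C)=CCB1OC(C)(C)C(C)(C)O1 | starting material
4 | methyl 4-(methoxymethoxy)-3,5-bis(3-methylbut-2-en-1-yl)benzoate | COCOc1c(CC=C(C)C)cc(cc1CC=C(C)C)C(=O)OC | intermediate
5 | N-methoxy-N-methylacetamide | CC(=O)N(C)OC | starting material
6 | lithium 1-[methoxy(methyl)amino]ethen-1-olate (lithium enolate of 5) | [Li+].[O-]C(=C)N(C)OC | intermediate (not isolated)
7 | N-methoxy-3-[4-(methoxymethoxy)-3,5-bis(3-methylbut-2-en-1-yl)phenyl]-N-methyl-3-oxopropanamide | COCOc1c(CC=C(C)C)cc(cc1CC=C(C)C)C(=O)CC(=O)N(C)OC | intermediate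
8 | (3S)-3-hydroxy-N-methoxy-3-[4-(methoxymethoxy)-3,5-bis(3-methylbut-2-en-1-yl)phenyl]-N-methylpropanamide | O[C@@H](CC(=O)N(C)OC)c1cc(CC=C(C)C)c(OCOC)c(CC=C(C)C)c1 | intermediate
9 | 3-bromo-5-chloro-4-hydroxybenzaldehyde | O=Cc1cc(Cl)c(O)c(Br)c1 | starting material
10 | 3-bromo-5-chloro-4-hydroxyphenyl formate | O=COc1cc(Cl)c(O)c(Br)c1 | intermediate (not isolated)
11 | 2-bromo-6-chlorobenzene-1,4-diol | Oc1cc(Cl)c(O)c(Br)c1 | intermediate
12 | 1-bromo-3-chloro-2,5-bis[(trimethylsilyl)oxy]benzene | C[Si](C)(C)Oc1cc(Cl)c(O[Si](C)(C)C)c(Br)c1 | intermediate (not isolated)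
13 | lithium 2-chloro-6-(trimethylsilyl)-4-[(trimethylsilyl)oxy]phenolate | [Li+].[O-]c1c(Cl)cc(O[Si](C)(C)C)cc1[Si](C)(C)C | intermediate (not isolated)
14 | 2-chloro-6-(trimethylsilyl)-4-[(trimethylsilyl)oxy]phenyl trifluoromethanesulfonate | C[Si](C)(C)Oc1cc(Cl)c(OS(=O)(=O)C(F)(F)F)c(c1)[Si](C)(C)C | intermediate (not isolated)
15 | 2-chloro-4-hydroxy-6-(trimethylsilyl)phenyl trifluoromethanesulfonate | Oc1cc(Cl)c(OS(=O)(=O)C(F)(F)F)c(c1)[Si](C)(C)C | intermediate
16 | 2-chloro-4-(methoxymethoxy)-6-(trimethylsilyl)phenyl trifluoromethanesulfonate | COCOc1cc(Cl)c(OS(=O)(=O)C(F)(F)F)c(c1)[Si](C)(C)C | intermediate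
17 | sodium (1S)-3-[methoxy(methyl)amino]-1-[4-(methoxymethoxy)-3,5-bis(3-methylbut-2-en-1-yl)phenyl]-3-oxopropan-1-olate | [Na+].[O-][C@@H](CC(=O)N(C)OC)c1cc(CC=C(C)C)c(OCOC)c(CC=C(C)C)c1 | intermediate (not isolated)
18 | 3-chloro-5-(methoxymethoxy)benzyne (1,2-didehydro-3-chloro-5-(methoxymethoxy)benzene) | COCOC1=CC#CC(Cl)=C1 | intermediate (not isolated)
19 | sodium 2-chloro-6-{(1S)-3-[methoxy(methyl)amino]-1-[4-(methoxymethoxy)-3,5-bis(3-methylbut-2-en-1-yl)phenyl]-3-oxopropoxy}-4-(methoxymethoxy)benzen-1-ide | [Na+].CON(C)C(=O)C[C@H](Oc1cc(OCOC)cc(Cl)[c-]1)c1cc(CC=C(C)C)c(OCOC)c(CC=C(C)C)c1 | intermediate (not isolated)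
20 | sodium (2S)-5-chloro-4-[methoxy(methyl)amino]-7-(methoxymethoxy)-2-[4-(methoxymethoxy)-3,5-bis(3-methylbut-2-en-1-yl)phenyl]-3,4-dihydro-2H-chromen-4-olate (either configuration at C4) | [Na+].CON(C)C1([O-])C[C@@H](c2cc(CC=C(C)C)c(OCOC)c(CC=C(C)C)c2)Oc2cc(OCOC)cc(Cl)c12 | intermediate (not isolated)
21 | (2S)-5-chloro-7-(methoxymethoxy)-2-[4-(methoxymethoxy)-3,5-bis(3-methylbut-2-en-1-yl)phenyl]-2,3-dihydro-4H-chromen-4-one | CC(C)=CCc1cc([C@@H]2CC(=O)c3c(Cl)cc(OCOC)cc3O2)cc(CC=C(C)C)c1OCOC | intermediate
22 | (2S)-7-(methoxymethoxy)-2-[4-(methoxymethoxy)-3,5-bis(3-methylbut-2-en-1-yl)phenyl]-2,3-dihydro-4H-chromen-4-one | CC(C)=CCc1cc([C@@H]2CC(=O)c3ccc(OCOC)cc3O2)cc(CC=C(C)C)c1OCOC | intermediate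
23 | abyssinone-IV, (2S)-7-hydroxy-2-[4-hydroxy-3,5-bis(3-methylbut-2-en-1-yl)phenyl]-2,3-dihydro-4H-chromen-4-one | CC(C)=CCc1cc([C@@H]2CC(=O)c3ccc(O)cc3O2)cc(CC=C(C)C)c1O | target

**Step count and risks**

Total step count: 10. Longest linear sequence: 7 steps (steps 1, 2, 3, 4, 8, 9, 10).

Steps most likely to fail:

1. Step 8. The ortho-chloroaryl anion may lose chloride to give a second aryne before it is acylated. It may also be protonated, which would give the uncyclised aryl ether, and the aryne may be attacked at the wrong carbon or consumed in ene reactions of the prenyl groups. Fallback (known chemistry), setting out from 7 and returning at 22: transfer hydrogenation of 7 with the enantiomeric catalyst RuCl[(R,R)-TsDPEN](p-cymene) should give (3R)-3-hydroxy-N-methoxy-3-[4-(methoxymethoxy)-3,5-bis(3-methylbut-2-en-1-yl)phenyl]-N-methylpropanamide F1. Addition of excess lithium 2-lithio-5-(methoxymethoxy)phenolate (from 2-bromo-5-(methoxymethoxy)phenol and two equivalents of n-BuLi, THF, −78 °C) to the Weinreb amide of F1 should give (3R)-3-hydroxy-1-[2-hydroxy-4-(methoxymethoxy)phenyl]-3-[4-(methoxymethoxy)-3,5-bis(3-methylbut-2-en-1-yl)phenyl]propan-1-one F2. Intramolecular Mitsunobu etherification of F2 (PPh3, DIAD, THF, 0 °C) should then close O1–C2 with inversion to the (2S)-flavanone 22. On this path the ring A fragment and step 9 are not needed.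

2. Step 9. The palladium hydride may isomerise or reduce the prenyl alkenes, oxidative addition into the aryl chloride may be slow, and prolonged heating may open ring C reversibly and erode the C2 configuration. Fallback, setting out from 21 and returning at 22: a metal-free photoredox hydrodechlorination (10-phenylphenothiazine, Bu3N, HCO2H, MeCN, 390 nm LEDs, rt). This replaces hydride transfer by single-electron reduction of the carbonyl-activated chloroarene, loss of chloride from the radical anion and hydrogen-atom transfer to the aryl radical; no new compound is made.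

3. Step 2. Allyl transposition may give branched (1,1-dimethylallyl) isomers, the second coupling next to the MOM ether may stall, and the boronate may protodeboronate or the ester hydrolyse under the aqueous base. Fallback, setting out from 2 and returning at 4: double Stille allylation with allyltributylstannane (Pd(PPh3)4, toluene, 100 °C), where transposition cannot change the product, should give methyl 4-(methoxymethoxy)-3,5-di(prop-2-en-1-yl)benzoate F3. Double cross-metathesis of F3 with 2-methylbut-2-ene (second-generation Grubbs catalyst, CH2Cl2, 40 °C) should then turn both allyl groups into prenyl groups and give 4.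

**Further compounds**

F1 | step 8 | (3R)-3-hydroxy-N-methoxy-3-[4-(methoxymethoxy)-3,5-bis(3-methylbut-2-en-1-yl)phenyl]-N-methylpropanamide | O[C@H](CC(=O)N(C)OC)c1cc(CC=C(C)C)c(OCOC)c(CC=C(C)C)c1
F2 | step 8 | (3R)-3-hydroxy-1-[2-hydroxy-4-(methoxymethoxy)phenyl]-3-[4-(methoxymethoxy)-3,5-bis(3-methylbut-2-en-1-yl)phenyl]propan-1-one | O[C@H](CC(=O)c1ccc(OCOC)cc1O)c1cc(CC=C(C)C)c(OCOC)c(CC=C(C)C)c1
F0 | step 9 | none | none
F3 | step 2 | methyl 4-(methoxymethoxy)-3,5-di(prop-2-en-1-yl)benzoate | COCOc1c(CC=C)cc(cc1CC=C)C(=O)OC
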